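## Analysis of the target

The target, 19, is an achiral diarylmethane: two hexasubstituted acylphloroglucinol rings joined by one CH2 group, with no stereocentre and no further ring. Ring A carries butyryl at C1, OH at C2, CH3 at C3, OH at C4, the bridge at C5 and OH at C6. Ring B carries the bridge at C1, OH at C2, propionyl at C3, OH at C4, CH3 at C5 and OCH3 at C6. The sensitive features are five free phenols on very electron-rich rings (air oxidation, O- against C-reactivity), two aryl ketones held in hydrogen-bonded chelates with their ortho hydroxyls, and the bridge itself, which acids can cut by ipso protonation and bases by quinone methide formation. Two things make the synthesis hard: the rings are different, so joining two finished phloroglucinols through a one-carbon electrophile would give homo- and hetero-dimers side by side; and the single methyl ether must sit on one particular oxygen of ring B and outlive the unmasking of the other five. The plan rests on the segment C2–C1–C6–C5 of ring B: an oxygenated carbon (C2), the bridge-bearing carbon (C1), the methoxy-bearing carbon (C6) and the methyl-bearing carbon (C5) are, in this order, the four carbons of a 1,3-dimethoxy-1-silyloxy diene, so the C6 oxygen can be a methyl enol ether from the start, while C3 with its propionyl group and C4 with its oxygen arrive together from an alkoxy ynone.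

## Retrosynthetic reasoning

19 from 18. The last bonds cut are four O–alkyl bonds: the three benzyl ethers of ring A and the ethyl ether on the C4 oxygen of ring B. They are cut last because the free phenols are the most troublesome groups of 19, and because in 18 every aromatic carbon of both rings is substituted, so benzyl cations released during the cleavage find no ring position to attack. The forward reaction has to tell the C4 ethyl ether from the C6 methyl ether: the first lies ortho to the propionyl carbonyl and can be held in a metal chelate, the second lies para to it and cannot. A boron Lewis acid would be tied up by the C2 hydroxyl and the carbonyl in a stable chelate and would leave the ethyl ether on the other side untouched unless forced, so an aluminium Lewis acid, which can strip a second ortho ether, is planned.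

18 from 17. The bond between ring A C1 and the butyryl carbonyl is cut next. In 17 this carbon is the only aromatic C–H of the whole molecule and ring A is a trialkoxy arene of the highest nucleophilicity, so a Friedel–Crafts acylation has one place to go. It is placed before the deprotection: on the tri-ether there are no ring A hydroxyls to be O-acylated, and the one open ring position is closed before any benzyl cation is set free.

17 from 10 and 14. Ring B is taken apart at C4–C5 and C2–C3, which turns it into the diene 10 (ring B C2, C1, C6, C5) and the ynone 14 (C3, C4). The bond from the bridge CH2 to ring B C1 is deliberately not cut: it is already in the diene, so the unsymmetrical diarylmethane never has to be made by coupling two arenes. The gain is that the C6 methoxy group is carried as the enol ether of the diene and is never a free hydroxyl, that the C2 oxygen emerges as a phenol, and that the C4 oxygen arrives as the ethoxy group of the alkyne. The forward reaction must form both bonds with the nucleophilic, methyl-bearing diene terminus on the ethoxy-bearing alkyne carbon, and then aromatise by loss of the ketal methoxy group at C2 as the alcohol.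

14 from 11 and 12. The C(sp)–C(=O) bond of the ynone is cut to the acetylide of 11 and the N-methoxy-N-methyl amide 12. The amide stops at the ketone stage, and both partners are commercial.

10 from 8, and 8 from 7. The O–Si bond of the ketene acetal and then the O–CH3 bond of the enol ether are cut. 8 has conjugatively acidic hydrogens only at its γ-carbon, so deprotonation and O-silylation can give only the extended diene. 8 in turn is the methyl enol ether of the β-keto ester 7.

7 from 6, and 6 from 4 and 5. The bond between the bridge carbon and the α-carbon of the keto ester (the future ring B C1) is cut as a C=C bond: condensation of aldehyde 4 with keto ester 5 gives 6, and conjugate reduction gives 7. Alkylating 5 with a benzylic electrophile made from 4 would take more steps, and such an electron-rich benzylic electrophile, with an unsubstituted, nucleophilic ring position, ionises readily and condenses with itself. The aldehyde is a stable electrophile.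

4 from 3, and 3 from 1. The three O–benzyl bonds and the ring–CHO bond are cut. Formylation comes first because the two open positions of 1 are equivalent. Benzylation comes second because the formyl group tempers the ring, so O-alkylation wins over C-benzylation. Benzyl is chosen because it can be removed without endangering an aryl methyl ether.

## Alternatives that were turned down

Alternative 1: The butyryl group is disconnected last at both bonds to its carbonyl carbon, ring A C1–C(=O) and C(=O)–propyl. In the forward sense the ring A aryl iodide A1, carbon monoxide A2 and B-propyl-9-borabicyclo[3.3.1]nonane A3 would be joined by Pd(PPh3)4 (zerovalent palladium) and K3PO4 to give the pentabenzyl ether A4 of the target, which hydrogenolysis would unmask. In its favour, the conditions are neutral, so the acid-labile bridge never meets a Lewis acid, and the position of the ketone is fixed by the iodide. On these two points it is stronger than the Friedel–Crafts step 9 of the chosen route. Against it, the iodide of A1 sits between two benzyloxy groups on an electron-rich ring, so oxidative addition is slow, and the acyl-palladium intermediate must form and transmetallate faster than direct coupling without carbonyl insertion. It also costs an iodination plus a three-component coupling where one acylation does the same job. Above all it is only a finishing move: A1 already contains the complete unsymmetrical dimer with the single methyl ether of ring B, so the real difficulties of the target are left to other chemistry. The chosen strategy spends its key step on exactly those difficulties and accepts a classical acylation for the butyryl group, with the carbonylative coupling kept as the fallback for step 9.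

Alternative 2: Ring A is built on the bridge by cutting C1–C2, C2–C3 and C4–C5 of ring A. On heating, the 3-benzyloxycyclobutenone A5, which carries ring B (as its dibenzyl ether) on the arylmethyl substituent, would undergo four-electron ring opening, [2+2] addition to 1-(triisopropylsilyloxy)propyne A6, a second ring opening and 6π electrocyclisation to give the ring A phenol A7. In A7, C2 OH is free, C4 is a silyl ether, C6 a benzyl ether and C1 still unsubstituted. In its favour, the pericyclic cascade is thermal and neutral, its regiochemistry is fixed by the polarity of A6, three ring bonds form in one operation, and it is arguably more predictable than a cycloaddition to the donor-substituted ynone 14. Against it, it constructs the wrong ring. Ring A has three free hydroxyls and is available whole from 1, so the differentiated oxygens that the benzannulation delivers are of no use. Ring B, whose methyl ether is the actual problem, must be made beforehand by other means and then carried, ketone included, through ketene chemistry to reach A5. A7 still lacks the butyryl group, so the endgame is no shorter. The chosen strategy buys ring A and builds ring B; the alternative does the opposite at the cost of several extra steps.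

Alternative 3: Ring B is cut at C3–C4 only and traced back to an open polyketide chain masked as the fully substituted pyranone A8 (4-methoxy, 3-methyl, 5-arylmethyl, 6-(2-oxobutyl)). Methanolic Mg(OMe)2 A9 would open the lactone of A8 to a methyl ester, and the magnesium-chelated carbanion between the two ketone carbonyls (ring B C3) would attack that ester carbon (ring B C4) in a Claisen closure to give A10, in which ring B is complete. In its favour, it is biomimetic, the methoxy group would come from the easy O-methylation of the pyranone 4-hydroxyl, and A10 has both ring B hydroxyls free, so no ethyl ether has to be cut at the end. On this point it is stronger than the chosen route. Against it, A8 is a fully substituted pyranone, and putting a benzyl group on its C5 and an acyl group on its C6 methyl takes a long sequence of regiochemically delicate enolate steps. After ring opening the open-chain intermediate can also close back to the lactone or fold by aldol condensation to an isomeric arene, so the decisive selectivity is left to chelation at the end of a long linear route. The chosen strategy reaches its precursor 10 in six steps from 1 and lets polarity matching decide the regiochemistry; it pays for this with one chelation-directed de-ethylation.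

Key step: step 8

Remark on the chemistry: the target is achiral. The double-bond geometry of 6, 8, 9 and 10 and the two stereocentres of the transient cycloadduct 15 are of no consequence; the SMILES show one representative isomer, and all isomers converge on 17. Compounds 1, 5, 11 (as a hexane solution) and 12 are taken as purchased.

## Route

Step 1
Reactants: 1 2,4,6-trihydroxytoluene
Product: 3 2,4,6-trihydroxy-3-methylbenzaldehyde, via aryl iminium chloride 2 (not isolated)
Conditions: POCl3, DMF, EtOAc, 0 °C → rt; then H2O, 60 °C
Reagents that add atoms: N,N-dimethylformamide, CN(C)C=O; water, O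
Why: Vilsmeier–Haack formylation; the two free ring positions of 1 are equivalent, and the iminium salt 2 is deactivated and precipitates, which should stop the reaction at monoformylation; hydrolysis of 2 gives the aldehyde.

Step 2
Reactants: 3 2,4,6-trihydroxy-3-methylbenzaldehyde
Product: 4 2,4,6-tris(benzyloxy)-3-methylbenzaldehyde
Conditions: BnBr, K2CO3, DMF, 60 °C
Reagents that add atoms: benzyl bromide, BrCc1ccccc1
Why: Williamson etherification; the formyl group lowers the C-nucleophilicity of the phenoxides, so O-benzylation should dominate over C-benzylation at the one free ring carbon; heating is needed for the two hydrogen-bonded ortho hydroxyls.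

Step 3
Reactants: 4 2,4,6-tris(benzyloxy)-3-methylbenzaldehyde; 5 methyl 3-oxopentanoate
Product: 6 methyl 2-[[2,4,6-tris(benzyloxy)-3-methylphenyl]methylidene]-3-oxopentanoate (E/Z mixture)
Conditions: piperidine (cat.), AcOH (cat.), PhMe, reflux, Dean–Stark
Reagents that add atoms: none
Why: Knoevenagel condensation; piperidine converts the hindered, electron-rich aldehyde into a more electrophilic iminium ion, the doubly activated CH2 of 5 adds, and azeotropic removal of water drives the equilibrium; the E/Z ratio does not matter because step 4 removes the double bond.

Step 4
Reactants: 6 methyl 2-[[2,4,6-tris(benzyloxy)-3-methylphenyl]methylidene]-3-oxopentanoate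
Product: 7 methyl 2-[[2,4,6-tris(benzyloxy)-3-methylphenyl]methyl]-3-oxopentanoate (racemic)
Conditions: Hantzsch ester (diethyl 2,6-dimethyl-1,4-dihydropyridine-3,5-dicarboxylate), PhMe/EtOH, 70 °C
Reagents that add atoms: none
Why: Conjugate transfer hydrogenation of the doubly activated alkene by the Hantzsch dihydropyridine, a hydride donor that leaves the ketone, the ester and the benzyl ethers alone (catalytic hydrogenation would strip the benzyl groups); the new α-stereocentre is racemic and is erased in step 5.

Step 5
Reactants: 7 methyl 2-[[2,4,6-tris(benzyloxy)-3-methylphenyl]methyl]-3-oxopentanoate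
Product: 8 methyl 3-methoxy-2-[[2,4,6-tris(benzyloxy)-3-methylphenyl]methyl]pent-2-enoate
Conditions: HC(OMe)3, H2SO4 (cat.), MeOH, rt → 50 °C
Reagents that add atoms: trimethyl orthoformate, COC(OC)OC
Why: Acid-catalysed enol ether formation (ketalisation by the orthoester, then loss of one alcohol), the usual entry to the ester precursors of Brassard-type dienes; double-bond isomers, and any β,γ-unsaturated isomer, give the same dienolate in step 6.

Step 6
Reactants: 8 methyl 3-methoxy-2-[[2,4,6-tris(benzyloxy)-3-methylphenyl]methyl]pent-2-enoate
Product: 10 (1E,3Z)-1,3-dimethoxy-2-[[2,4,6-tris(benzyloxy)-3-methylphenyl]methyl]-1-(trimethylsilyloxy)penta-1,3-diene, via lithium dienolate 9 (not isolated)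
Conditions: LiN(i-Pr)2 (LDA), THF, −78 °C; Me3SiCl, −78 → 0 °C
Reagents that add atoms: chlorotrimethylsilane, C[Si](C)(C)Cl
Why: Kinetic γ-deprotonation of the β-methoxy enoate, whose only conjugatively acidic hydrogens are on C4, gives the extended dienolate 9, and the hard silyl chloride traps it on oxygen (standard preparation of vinylketene acetals). Allylic strain should place the C4 methyl away from the fully substituted C2; 10 is hydrolytically labile and is used crude.

Step 7
Reactants: 11 ethoxyacetylene; 12 N-methoxy-N-methylpropanamide
Product: 14 1-ethoxypent-1-yn-3-one, via lithium ethoxyacetylide 13 (not isolated)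
Conditions: n-BuLi, THF, −78 °C; then 12, −78 → −20 °C; AcOH, −78 °C
Reagents that add atoms: none
Why: Deprotonation of the terminal alkyne and acylation of the lithium acetylide with a Weinreb amide; the chelated tetrahedral adduct prevents double addition, and a cold non-aqueous acid quench avoids hydration of the push–pull ynone, which is kept in solution because it is volatile.

Step 8
Reactants: 10 (1E,3Z)-1,3-dimethoxy-2-[[2,4,6-tris(benzyloxy)-3-methylphenyl]methyl]-1-(trimethylsilyloxy)penta-1,3-diene; 14 1-ethoxypent-1-yn-3-one
Product: 17 1-[6-ethoxy-2-hydroxy-4-methoxy-5-methyl-3-[[2,4,6-tris(benzyloxy)-3-methylphenyl]methyl]phenyl]propan-1-one, via cyclohexadiene cycloadduct 15 (not isolated), via aryl trimethylsilyl ether 16 (not isolated)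
Conditions: PhMe, rt → 80 °C; then 1 M HCl, THF, 0 °C → rt
Reagents that add atoms: none
Why: Diels–Alder addition of a Brassard-type vinylketene acetal to an acetylenic ketone followed by aromatisation, the known route from 1,1-dioxygenated dienes and ynones to phenols, applied here to a β-ethoxy ynone. The diene is nucleophilic at its methyl-bearing terminus and the ynone, polarised in the same sense by carbonyl pull and ethoxy push, is electrophilic at the ethoxy-bearing carbon, so this bond (ring B C4–C5) leads. The ketene acetal carbon then bonds to the acyl-bearing carbon (ring B C2–C3), either in one asynchronous [4+2] event or, in the stepwise limit, by 6-endo collapse of an allenolate onto the dioxygen-stabilised cation; this closes ring B as the cyclohexa-1,4-diene 15. 15 has a single ring hydrogen (at C5) and its leaving groups on the ketal carbon across the ring (C2), so 1,4-elimination of methanol is the only aromatisation path and gives the aryl silyl ether 16. Dilute acid completes this and cleaves the O–Si bond to give phenol 17, which is stabilised by a hydrogen bond to the propionyl carbonyl. The two stereocentres of 15 are transient and uncontrolled, and none remains. The selectivity needed is regiochemical and is secured by the matched polarisation of both partners, since the reverse orientation would have to join the two nucleophilic carbons and the two electrophilic ones. The temperature is kept at or below 80 °C because ethyl ynol ethers lose ethylene by retro-ene fragmentation at higher temperature, and an excess of the ynone compensates for its lowered dienophilicity.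

Step 9
Reactants: 17 1-[6-ethoxy-2-hydroxy-4-methoxy-5-methyl-3-[[2,4,6-tris(benzyloxy)-3-methylphenyl]methyl]phenyl]propan-1-one
Product: 18 1-[2,4,6-tris(benzyloxy)-3-methyl-5-[(4-ethoxy-2-hydroxy-6-methoxy-5-methyl-3-propanoylphenyl)methyl]phenyl]butan-1-one
Conditions: n-PrCOCl, SnCl4, CH2Cl2, −40 → −20 °C
Reagents that add atoms: butanoyl chloride, CCCC(Cl)=O
Why: Friedel–Crafts acylation at the only aromatic C–H of the molecule, on a trialkoxy-dialkyl arene reactive enough for the mild Lewis acid SnCl4 at low temperature; the ring B phenol and ketone are tied up as a tin chelate, so O-acylation is not expected. SnCl4 below −20 °C should leave the benzyl and ethyl ethers in place, and a benzyl group lost here would cost nothing because step 10 removes all three.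

Step 10
Reactants: 18 1-[2,4,6-tris(benzyloxy)-3-methyl-5-[(4-ethoxy-2-hydroxy-6-methoxy-5-methyl-3-propanoylphenyl)methyl]phenyl]butan-1-one
Product: 19 1-[3-[(2,4-dihydroxy-6-methoxy-5-methyl-3-propanoylphenyl)methyl]-2,4,6-trihydroxy-5-methylphenyl]butan-1-one (target)
Conditions: AlCl3, C6HMe5, CH2Cl2, 0 °C → rt; then 1 M HCl
Reagents that add atoms: none
Why: Lewis-acid ether cleavage: AlCl3 ionises the three benzyl ethers, with pentamethylbenzene taking up the benzyl cations, and cleaves the ethyl ether through an aluminium chelate between the propionyl carbonyl and the C4 oxygen, chloride attacking the ethyl carbon (the classical dealkylation ortho to an aryl ketone, which AlCl3 carries on to the second ortho oxygen where a boron trihalide tends to stop). The C6 methyl ether is para to the carbonyl, cannot chelate and should survive at room temperature; both rings are fully substituted, so C-benzylation has no site.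

## Compound list

1 | 2,4,6-trihydroxytoluene | Cc1c(O)cc(O)cc1O | starting material
2 | N-[(2,4,6-trihydroxy-3-methylphenyl)methylidene]-N-methylmethanaminium chloride (aryl iminium chloride) | C[N+](C)=Cc1c(O)cc(O)c(C)c1O.[Cl-] | intermediate
3 | 2,4,6-trihydroxy-3-methylbenzaldehyde | Cc1c(O)cc(O)c(C=O)c1O | intermediate
4 | 2,4,6-tris(benzyloxy)-3-methylbenzaldehyde | Cc1c(OCc2ccccc2)cc(OCc2ccccc2)c(C=O)c1OCc1ccccc1 | intermediate
5 | methyl 3-oxopentanoate | CCC(=O)CC(=O)OC | starting material
6 | methyl 2-[[2,4,6-tris(benzyloxy)-3-methylphenyl]methylidene]-3-oxopentanoate (E/Z mixture, Z drawn) | CCC(=O)/C(=C/c1c(OCc2ccccc2)cc(OCc2ccccc2)c(C)c1OCc1ccccc1)C(=O)OC | intermediate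
7 | methyl 2-[[2,4,6-tris(benzyloxy)-3-methylphenyl]methyl]-3-oxopentanoate (racemic) | CCC(=O)C(Cc1c(OCc2ccccc2)cc(OCc2ccccc2)c(C)c1OCc1ccccc1)C(=O)OC | intermediate
8 | methyl 3-methoxy-2-[[2,4,6-tris(benzyloxy)-3-methylphenyl]methyl]pent-2-enoate (E drawn; isomer mixture tolerated) | CC/C(OC)=C(\C(=O)OC)Cc1c(OCc2ccccc2)cc(OCc2ccccc2)c(C)c1OCc1ccccc1 | intermediate
9 | lithium (1Z,3Z)-1,3-dimethoxy-2-[[2,4,6-tris(benzyloxy)-3-methylphenyl]methyl]penta-1,3-dien-1-olate (lithium dienolate) | C/C=C(\OC)/C(Cc1c(OCc2ccccc2)c(C)c(OCc2ccccc2)cc1OCc1ccccc1)=C(\OC)O[Li] | intermediate
10 | (1E,3Z)-1,3-dimethoxy-2-[[2,4,6-tris(benzyloxy)-3-methylphenyl]methyl]-1-(trimethylsilyloxy)penta-1,3-diene | C/C=C(\OC)/C(Cc1c(OCc2ccccc2)c(C)c(OCc2ccccc2)cc1OCc1ccccc1)=C(\OC)O[Si](C)(C)C | intermediate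
11 | ethoxyacetylene (ethoxyethyne) | CCOC#C | starting material
12 | N-methoxy-N-methylpropanamide | CCC(=O)N(C)OC | starting material
13 | lithium ethoxyacetylide | CCOC#C[Li] | intermediate
14 | 1-ethoxypent-1-yn-3-one | CCOC#CC(=O)CC | intermediate
15 | 1-[2-ethoxy-4,6-dimethoxy-3-methyl-5-[[2,4,6-tris(benzyloxy)-3-methylphenyl]methyl]-6-(trimethylsilyloxy)cyclohexa-1,4-dien-1-yl]propan-1-one (cycloadduct, diastereomer mixture, racemic) | CCOC1=C(C(=O)CC)C(OC)(O[Si](C)(C)C)C(Cc2c(OCc3ccccc3)c(C)c(OCc3ccccc3)cc2OCc2ccccc2)=C(OC)C1C | intermediate
16 | 1-[6-ethoxy-4-methoxy-5-methyl-3-[[2,4,6-tris(benzyloxy)-3-methylphenyl]methyl]-2-(trimethylsilyloxy)phenyl]propan-1-one (aryl trimethylsilyl ether) | CCOc1c(C)c(OC)c(Cc2c(OCc3ccccc3)c(C)c(OCc3ccccc3)cc2OCc2ccccc2)c(O[Si](C)(C)C)c1C(=O)CC | intermediate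
17 | 1-[6-ethoxy-2-hydroxy-4-methoxy-5-methyl-3-[[2,4,6-tris(benzyloxy)-3-methylphenyl]methyl]phenyl]propan-1-one | CCOc1c(C)c(OC)c(Cc2c(OCc3ccccc3)c(C)c(OCc3ccccc3)cc2OCc2ccccc2)c(O)c1C(=O)CC | intermediate
18 | 1-[2,4,6-tris(benzyloxy)-3-methyl-5-[(4-ethoxy-2-hydroxy-6-methoxy-5-methyl-3-propanoylphenyl)methyl]phenyl]butan-1-one | CCCC(=O)c1c(OCc2ccccc2)c(C)c(OCc2ccccc2)c(Cc2c(O)c(C(=O)CC)c(OCC)c(C)c2OC)c1OCc1ccccc1 | intermediate
19 | 1-[3-[(2,4-dihydroxy-6-methoxy-5-methyl-3-propanoylphenyl)methyl]-2,4,6-trihydroxy-5-methylphenyl]butan-1-one | CCCC(=O)c1c(O)c(C)c(O)c(Cc2c(O)c(C(=O)CC)c(O)c(C)c2OC)c1O | target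

## Step count and risk

Total: 10 steps. Longest linear sequence: 9 steps (1 → 3 → 4 → 6 → 7 → 8 → 10 → 17 → 18 → 19, that is steps 1–6 and 8–10); step 7 is a one-step side branch that supplies 14.

Least certain steps:

Step 8 (key step). The cycloaddition may not go to completion. The ethoxy donor lowers the electrophilicity of 14, and the fully substituted diene 10 reaches its s-cis conformation reluctantly. The temperature cannot be raised freely, because 14 then fragments by loss of ethylene, and 10 can desilylate back to 8 in the meantime. A second failure mode is interruption after the first bond: silyl transfer to the allenolate oxygen gives an open-chain Michael adduct that does not close thermally. The fallback sets out from 10 and 14 and returns at 17. It makes the two bonds one after the other by ionic chemistry. A Mukaiyama–Michael addition promoted by Me3SiOTf (cat.) or TiCl4 in CH2Cl2 at −78 °C, followed by aqueous work-up, should give the open-chain adduct methyl 5-ethoxy-3-methoxy-4-methyl-7-oxo-2-[[2,4,6-tris(benzyloxy)-3-methylphenyl]methyl]nona-2,5-dienoate F1. Treatment of this with the non-nucleophilic base LiN(SiMe3)2 in THF (−78 → 0 °C) should remove the doubly vinylogous hydrogen at C4. The resulting dienolate would attack the ester through its ketone α-carbon in a vinylogous Dieckmann closure, and loss of methoxide and tautomerisation give 17.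

Step 10. Forcing four ethers off in one Lewis-acid operation may go too far: demethylation at the hindered C6 oxygen once the reaction is warmed to finish the ethyl ether, or acid-induced scission of the methylene bridge by ipso protonation while benzyl cations and HCl are present. The fallback sets out from 18 and returns at 19, separating the two tasks. Hydrogenolysis (H2, Pd/C (palladium metal on carbon), EtOAc/MeOH, rt) removes the three benzyl groups under neutral conditions and should give 1-[3-[(4-ethoxy-2-hydroxy-6-methoxy-5-methyl-3-propanoylphenyl)methyl]-2,4,6-trihydroxy-5-methylphenyl]butan-1-one F2. MgI2 etherate (PhMe/THF, 60 °C), a weak Lewis acid that dealkylates only an oxygen it can hold in a chelate with a neighbouring carbonyl, then cuts the ethyl ether alone and gives 19.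

Step 9. Electrophilic attack may occur at the bridge-bearing carbon of ring A instead of the free one, with loss of the ring B benzyl cation (acyl-dealkylation), or the Lewis acid may remove benzyl groups before acylation is complete and so allow C-benzylation of the open position. The fallback sets out from 17 and returns at 18 without any Lewis acid. Iodination of the free ring A position (N-iodosuccinimide, MeCN, 0 °C) should give 1-[6-ethoxy-2-hydroxy-4-methoxy-5-methyl-3-[[2,4,6-tris(benzyloxy)-3-iodo-5-methylphenyl]methyl]phenyl]propan-1-one F3. A carbonylative Suzuki–Miyaura coupling of this with B-propyl-9-borabicyclo[3.3.1]nonane A3 under carbon monoxide A2 (1 atm), with Pd(PPh3)4 (zerovalent palladium) and K3PO4 in dioxane at 60 °C, then builds the butyryl group and gives 18.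

Step 5. Enol ether formation may stall at the ketal stage with this hindered α-substituted keto ester, and prolonged acid may instead fragment the electron-rich benzyl–carbon bond or let orthoester-derived cations attack the open ring A position. The fallback sets out from 7 and returns at 8 and makes no new compound. It O-methylates the preformed enolate (Cs2CO3 or KH, Me2SO4, DMF): a dissociated enolate with a hard methylating agent reacts at oxygen, the more so here because C-methylation would create a quaternary carbon.

Step 3. The condensation may be slow and incomplete, because the aldehyde carbonyl is flanked by two benzyloxy groups and deactivated by three oxygen donors, and the equilibrium with the hindered alkene 6 is unfavourable. The fallback sets out from 4 and returns at 7, bypassing 6. NaBH4 (MeOH/THF, 0 °C) reduces 4 to [2,4,6-tris(benzyloxy)-3-methylphenyl]methanol F4. PBr3 (Et2O, −20 °C) converts this into 1,3,5-tris(benzyloxy)-2-(bromomethyl)-4-methylbenzene F5, which is not stored but added at once to the sodium enolate of 5 (NaH, THF, 0 °C) to give 7 by C-alkylation.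

## Further compounds

F1 | step 8 | methyl 5-ethoxy-3-methoxy-4-methyl-7-oxo-2-[[2,4,6-tris(benzyloxy)-3-methylphenyl]methyl]nona-2,5-dienoate (racemic, double-bond isomers) | CCOC(=CC(=O)CC)C(C)C(OC)=C(Cc1c(OCc2ccccc2)c(C)c(OCc2ccccc2)cc1OCc1ccccc1)C(=O)OC
F2 | step 10 | 1-[3-[(4-ethoxy-2-hydroxy-6-methoxy-5-methyl-3-propanoylphenyl)methyl]-2,4,6-trihydroxy-5-methylphenyl]butan-1-one | CCCC(=O)c1c(O)c(C)c(O)c(Cc2c(O)c(C(=O)CC)c(OCC)c(C)c2OC)c1O
F3 | step 9 | 1-[6-ethoxy-2-hydroxy-4-methoxy-5-methyl-3-[[2,4,6-tris(benzyloxy)-3-iodo-5-methylphenyl]methyl]phenyl]propan-1-one | CCOc1c(C)c(OC)c(Cc2c(OCc3ccccc3)c(C)c(OCc3ccccc3)c(I)c2OCc2ccccc2)c(O)c1C(=O)CC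
F0 | step 5 | none | none
F4 | step 3 | [2,4,6-tris(benzyloxy)-3-methylphenyl]methanol | Cc1c(OCc2ccccc2)cc(OCc2ccccc2)c(CO)c1OCc1ccccc1
F5 | step 3 | 1,3,5-tris(benzyloxy)-2-(bromomethyl)-4-methylbenzene | Cc1c(OCc2ccccc2)cc(OCc2ccccc2)c(CBr)c1OCc1ccccc1
A1 | alternative 1 | 1-[2,6-bis(benzyloxy)-4-methoxy-3-methyl-5-[[2,4,6-tris(benzyloxy)-3-iodo-5-methylphenyl]methyl]phenyl]propan-1-one (ring A aryl iodide) | Ic1c(OCc2ccccc2)c(C)c(OCc2ccccc2)c(Cc2c(OCc3ccccc3)c(C(=O)CC)c(OCc3ccccc3)c(C)c2OC)c1OCc1ccccc1
A2 | alternative 1 | carbon monoxide | [C-]#[O+]
A3 | alternative 1 | B-propyl-9-borabicyclo[3.3.1]nonane | CCCB1C2CCCC1CCC2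
A4 | alternative 1 | pentabenzyl ether of the target | CCCC(=O)c1c(OCc2ccccc2)c(C)c(OCc2ccccc2)c(Cc2c(OCc3ccccc3)c(C(=O)CC)c(OCc3ccccc3)c(C)c2OC)c1OCc1ccccc1
A5 | alternative 2 | 3-(benzyloxy)-2-[[2,4-bis(benzyloxy)-6-methoxy-5-methyl-3-propanoylphenyl]methyl]cyclobut-2-en-1-one | O=C1CC(OCc2ccccc2)=C1Cc1c(OCc2ccccc2)c(C(=O)CC)c(OCc2ccccc2)c(C)c1OC
A6 | alternative 2 | 1-(triisopropylsilyloxy)propyne | CC#CO[Si](C(C)C)(C(C)C)C(C)C
A7 | alternative 2 | ring A phenol with C2 OH free, C4 triisopropylsilyl ether, C6 benzyl ether, C1 unsubstituted | Cc1c(O)cc(OCc2ccccc2)c(Cc2c(OCc3ccccc3)c(C(=O)CC)c(OCc3ccccc3)c(C)c2OC)c1O[Si](C(C)C)(C(C)C)C(C)C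
A8 | alternative 3 | 4-methoxy-3-methyl-6-(2-oxobutyl)-5-[[2,4,6-tris(benzyloxy)-3-methylphenyl]methyl]pyran-2-one | CCC(=O)CC1=C(Cc2c(OCc3ccccc3)c(C)c(OCc3ccccc3)cc2OCc2ccccc2)C(OC)=C(C)C(=O)O1
A9 | alternative 3 | magnesium dimethoxide, Mg(OMe)2 | [Mg+2].C[O-].C[O-]
A10 | alternative 3 | 1-[2,6-dihydroxy-4-methoxy-3-methyl-5-[[2,4,6-tris(benzyloxy)-3-methylphenyl]methyl]phenyl]propan-1-one | CCC(=O)c1c(O)c(C)c(OC)c(Cc2c(OCc3ccccc3)c(C)c(OCc3ccccc3)cc2OCc2ccccc2)c1O
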